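No step of this flask ended a chain, so J and G together stayed at the charged J, while Q, X and E together stayed at the charged Q.

    Q + J → G + X (k1 = 5.0 M⁻¹ h⁻¹)
    Q + G → X + G, rate k2*[G]*[Q] (k2 = 380 M⁻¹ h⁻¹)
    X + G → Q + G, rate k3*[G] as long as [X] is above zero (k3 = 0.71 h⁻¹)
    Q → E (k4 = 3.6 × 10⁻⁴ h⁻¹)

Q 0.035 M; J 84 µM; time 30 h

- average number of monomer units in a chain (chains begun, living or dead) at 30 h
- part of the Q that has reacted at 30 h

I turned the question round: what must hold for Q to stand at its floor, where the forward and back steps cancel? With G steady, Q falls pseudo-first-order toward that floor, the back constant over the forward constant, 1.87 mM. Its lifetime τ, one over the forward constant times the charged J, is 31.3 h. But G arrives late: J lives about 5.71 h at the charged Q, and 5.25 such lifetimes fit the run. So I took nearly all of J as begun and charged the run a lag of one J lifetime. I dropped the step from Q to E, because the half-life of Q by it, 80 d, is long against 30 h.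

My quantity is the lifetime count n, the run less the lag, divided by τ: 0.775. I chose to count Q as standing at its floor from n of 3, which leaves 4.98% of the excess over the floor. This flask stood below that, with 46.1% of the excess left. So I reckoned Q at 17.1 mM, c at 51.1%, and dp at 213, taking reacted Q as the monomer in chains and charged J as the chains begun.

The forecast gave dp 213 and c 51%, reasoning that “Q relaxes toward the reversible-propagation floor”.

The flask gave dp 214 and c 51.1%. At n of 0.775, it was still making X 9.18 times faster than it used X up. The same flask read at 3.0 d has n of 2.12, which puts Q at 5.86 mM, or 16.7% of the charge, and that flask held 17%.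

The constants used here were chosen freely; the result is computed.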